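**Conventions and assumptions**

- Ring locants C1–C6 are those of the target and are kept for every intermediate: C1 and C4 carbonyl carbons, C2 hydroxyl, C3 docosyl, C5 methoxy, C6 hydrogen.
- Compound numbers: 1 Cr(CO)6; 2 lithium acyl chromate; 3 methyl(methoxy)carbene complex; 4 1-bromodocosane; 5 its Grignard reagent; 6 tricosanal; 7 lithium "enolate" of 3; 8 aldol adduct; 9 its mesylate; 10 alkenyl carbene complex; 11 chloroacetaldehyde dimethyl acetal; 12 sodium methoxyethynide; 13 methoxyethyne; 14 Cr(CO)3 complex of 15; 15 2-docosyl-4,6-dimethoxyphenol; 16 2-docosyl-6-methoxy-1,4-benzoquinone; 17 triacetate; 18 triol; 19 target.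
- Remark on the chemistry: methoxyethyne 13 is volatile and not a stock reagent, so it is made in one step. The chain is taken from 1-bromodocosane 4 because one Grignard formylation reaches tricosanal 6 directly.

## Analysis of the target

Compound 19 is 3-docosyl-2-hydroxy-5-methoxy-1,4-benzoquinone: one six-membered ring with carbonyls at C1 and C4, a hydroxyl at C2, an unbranched C22 chain at C3, a methoxy group at C5 and a hydrogen at C6. It has no stereocentre and no double bond outside the ring, so the whole problem is regiochemistry on one ring. The two oxygen substituents are close relatives: C2–OH is a vinylogous acid (through C3 to C4=O) and C5–OMe is a vinylogous ester (through C6 to C1=O). Telling them apart late, by selective methylation of a dihydroxyquinone, would therefore rest on a small difference. The quinone is sensitive to reduction, base and nucleophiles, the vinylogous ester is exchanged or cleaved by acidic alcohols and aqueous acid or base, and the docosyl chain makes every intermediate a wax that dissolves poorly in cold or polar media. The difficulty is to place the chain beside the free hydroxyl and the methyl ether across the ring without ever having to distinguish two near-equivalent oxygens. The route rests on the fact that the para carbons C1 and C4 divide the ring into two two-carbon pieces, C2=C3 carrying the chain and C5=C6 carrying the methoxy group. As a 4-methoxyphenol oxygenated at C1 and C4, this is the pattern of a chromium carbene benzannulation: C1 from the carbene carbon, C2–C3 from its alkenyl group, C4 from a carbonyl ligand, and C5–C6 from a terminal ynol ether. The C5 oxygen thus arrives already methylated, and the C2 oxygen is added last at the only position the methoxyquinone leaves open to a nucleophile.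

## Retrosynthetic reasoning

**19 from 17 via 18.** No skeletal bond is cut. The target is the oxidation product of triol 18, which is handled as its triacetate 17. Three acetyl–oxygen bonds are cleaved and two electrons removed. The gain is that the C2 oxygen can be carried in a form that is stable to storage, and the C5 methyl ether is an ordinary aryl ether until the last oxidation.

**17 from 16.** The C2–O bond is cut. In quinone 16 the C5 methoxy group deactivates C1=O as a vinylogous ester and makes C6 the electron-rich end of an enol ether. That leaves C2, the β-carbon of the enone C4(=O)–C3=C2, as the one site for conjugate addition. The forward reaction has to add an oxygen nucleophile there and aromatise, which a reductive acetoxylation does in one operation.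

**16 from 15.** Only the oxidation level changes: the C1 methoxy group of phenol 15 is a masked carbonyl. The forward step must oxidise the 4-methoxyphenol to the para-quinone and leave the C5 methoxy group, which is ortho to the phenol, in place.

**15 from 10 and 13 (the key disconnection).** Three ring bonds are cut: C1–C6, C4–C5 and C3–C4. C4 is returned to a carbonyl ligand of the alkenyl carbene complex 10, and C5–C6 to methoxyethyne 13. Cutting here, and not at a C–O bond, puts each differentiated substituent on its own acyclic partner: the chain on the alkene of 10, the surviving methoxy group on 13, and the sacrificial methoxy group on the carbene carbon. The forward reaction must join the unsubstituted alkyne carbon to the carbene carbon, insert CO at the oxygen-bearing alkyne carbon, and close the ring onto C3.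

**10 from 3 and 6 via 8.** The C2=C3 double bond is cut as an aldol condensation. The methyl group of complex 3 is acidic, so the whole C22 chain can be delivered as the simple aldehyde 6. The aldehyde carbon becomes ring carbon C3. Addition to 8 and elimination through 9 are separated so that each can be run under its best conditions.

**3 from 1; 6 from 4; 13 from 11.** Complex 3 comes from a carbonyl ligand of 1 by addition of a methyl nucleophile and O-methylation of acylate 2. Aldehyde 6 comes from bromide 4 by one-carbon extension through Grignard reagent 5. Alkyne 13 comes from acetal 11 by double elimination through the acetylide 12. All three are short and use standard reactions, so the risk of the route is concentrated in the benzannulation.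

## Alternatives that were turned down

**Alternative 1: double Claisen condensation of a 1,2-diketone with an oxalate.**
- Disconnection: C3–C4 and C5–C6 are cut, so that C4 and C5 come from dimethyl oxalate A3 and C6, C1, C2, C3 from hexacosane-2,3-dione A2.
- Forward key step: under alkoxide base the methyl and the α-methylene of A2 each acylate on A3, closing the ring directly as 3-docosyl-2,5-dihydroxy-1,4-benzoquinone A1.
- For: two C–C bonds in one flask from cheap reagents, no redox adjustment, no stoichiometric metal, and probably about half the step count of the chosen route.
- Against: A2 must be prepared, and enolisable 1,2-diketones self-condense under the same base. More seriously, A1 carries two hydroxyls that differ only in having docosyl or hydrogen as neighbour, so mono-methylation at the C5 oxygen rests on a modest steric bias. The wrong ether and the dimethyl ether are expected alongside the right one.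
- Comparison: Alternative 1 is clearly stronger in step economy and cost. The chosen route never needs to tell the two oxygens apart, because the C5 oxygen is methylated from the start and the C2 oxygen is introduced afterwards.

**Alternative 2: photochemical vinylketene–siloxyalkyne benzannulation.**
- Disconnection: the ring is cut into a four-carbon vinylketene, generated from (E)-1-diazo-4-methoxybut-3-en-2-one A5, and the two carbons of 1-(triisopropylsilyloxy)tetracos-1-yne A6.
- Forward key step: photochemical Wolff rearrangement of A5, [2+2] addition of the ketene to A6, four-electron ring opening and six-electron closure give 2-docosyl-6-methoxy-3-(triisopropylsilyloxy)phenol A4.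
- For: no metal, and the regiochemistry is fixed by the polarity of ketene and ynol ether. Three oxygens are written in three different forms (OH, OMe, OSi), so the C2 oxygen is already present and the endgame is only para-oxidation of the phenol and desilylation. On that point it is stronger than the chosen route, which needs a separate C2 oxygenation.
- Against: A5 needs diazo chemistry on a vinylogous ester and gives an electron-rich, polymerisation-prone vinylketene. A6 needs a multi-step ynolate homologation on a waxy long-chain ester, and the photochemical step must be run dilute on poorly soluble material. The fourth oxygen (C1) still has to be added by oxidation.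
- Comparison: the overall length is similar. The chosen route offers simpler, non-hazardous building blocks (an aldehyde, Cr(CO)6 and a one-step ynol ether) and thermal rather than photochemical ring formation, at the price of stoichiometric chromium.

**Alternative 3: biomimetic tetraketide aldol to an alkylresorcinol.**
- Disconnection: the ring is opened between the ester-bearing and chain-bearing carbons to the linear methyl 3,5,7-trioxononacosanoate A8.
- Forward key step: intramolecular aldol condensation of the C2 methylene of A8 onto its C7 ketone and aromatisation give methyl 6-docosyl-2,4-dihydroxybenzoate A7.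
- For: the cyclisation of triketo esters is dependable, metal-free and mirrors the biosynthesis. The chain is placed without ambiguity.
- Against: A8 needs polyanion acylation chemistry, and A7 has only two ring oxygens, meta to each other. After ester removal to 5-docosylresorcinol A9, two further oxygens must be introduced and the four oxygens then differentiated (one methylated, one free, two as carbonyls). The endgame is therefore long and regiochemically delicate.
- Comparison: its ring-forming step is safer than the benzannulation chosen here. The chosen route installs three of the four oxygens, already differentiated, in the ring-forming step and needs only one further oxygenation.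

Key step: step 6

## Route

Step 1
Reactants: 1 chromium hexacarbonyl, Cr(CO)6
Product: 3 pentacarbonyl(1-methoxyethylidene)chromium, via lithium acetylpentacarbonylchromate 2 (not isolated)
Conditions: MeLi, Et2O, 0 °C to rt; then Me3OBF4, H2O–CH2Cl2, 0 °C
Reagents that add atoms: methyllithium, C[Li]; trimethyloxonium tetrafluoroborate, C[O+](C)C.F[B-](F)(F)F
Why: Fischer carbene synthesis: the alkyllithium adds to a carbonyl ligand and the acyl metalate 2 is alkylated on oxygen by the hard oxonium salt, so the carbene carbon and its oxygen both come from CO.

Step 2
Reactants: 4 1-bromodocosane
Product: 6 tricosanal, via docosylmagnesium bromide 5 (not isolated)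
Conditions: Mg, THF, 55 °C; then DMF, 0 °C to rt; aq. HCl
Reagents that add atoms: N,N-dimethylformamide, CN(C)C=O
Why: Bouveault aldehyde synthesis: the primary Grignard reagent adds once to the formamide and the magnesium hemiaminal persists until acidic work-up, so the chain should be extended by exactly one carbon at the aldehyde level.

Step 3
Reactants: 3 pentacarbonyl(1-methoxyethylidene)chromium; 6 tricosanal
Product: 8 pentacarbonyl(3-hydroxy-1-methoxypentacosylidene)chromium (racemic), via lithium pentacarbonyl(1-methoxyethenyl)chromate 7 (not isolated)
Conditions: n-BuLi, THF, −78 °C; then 6 premixed with TiCl4 in CH2Cl2, −78 to −30 °C; aq. NaHCO3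
Reagents that add atoms: none
Why: Lewis acid-mediated aldol addition of a Fischer carbene "enolate": the methyl group of 3 is strongly acidic, and its delocalised anion 7, too weak a nucleophile for a free aldehyde, should add once the aldehyde is activated by TiCl4. The carbinol carbon (the later ring carbon C3) is formed racemic and loses its stereochemistry in step 4.

Step 4
Reactants: 8 pentacarbonyl(3-hydroxy-1-methoxypentacosylidene)chromium
Product: 10 pentacarbonyl[(E)-1-methoxypentacos-2-enylidene]chromium, via mesylate 9 (not isolated)
Conditions: MsCl, Et3N, CH2Cl2, 0 °C to rt
Reagents that add atoms: none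
Why: sulfonylation followed by E1cB elimination, fast because the proton next to the carbene carbon is acidic. The conjugated (E)-alkene is expected because the chain avoids the bulky (CO)5Cr=C(OMe) unit in the stabilised carbanion.

Step 5
Reactants: 11 chloroacetaldehyde dimethyl acetal
Product: 13 methoxyethyne, via sodium methoxyethynide 12 (not isolated)
Conditions: NaNH2 (3 equiv), liq. NH3, −33 °C; evaporate NH3; then cold sat. aq. NaCl, distil into THF at −78 °C
Reagents that add atoms: none
Why: two successive base-induced 1,2-eliminations (methanol, then HCl) give the ynol ether, which the third equivalent of amide holds as the stable acetylide 12 until protonation. The product is kept as a cold THF solution because it boils near room temperature.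

Step 6
Reactants: 10 pentacarbonyl[(E)-1-methoxypentacos-2-enylidene]chromium; 13 methoxyethyne
Product: 15 2-docosyl-4,6-dimethoxyphenol, via tricarbonylchromium arene complex 14 (not isolated)
Conditions: 13 (3 equiv), THF (0.05 M), sealed tube, 55–60 °C, Ar; then air, Et2O, rt
Reagents that add atoms: none
Why: On warming, 10 loses one cis carbonyl ligand and binds 13; the nucleophilic unsubstituted alkyne carbon C6 attacks the electrophilic carbene carbon C1 (bond C1–C6), so that the oxygen-bearing carbon C5 becomes the new, donor-stabilised carbene carbon of a chromium dienylcarbene. Migration of a carbonyl ligand onto C5 (bond C4–C5) gives a chromium-bound dienylketene, and closure of the ketene carbon C4 onto the chain-bearing alkene carbon C3 (bond C3–C4) forms the ring; enolisation then gives the arene as its Cr(CO)3 complex 14, from which air releases 15. The closest known reaction type is the Dötz benzannulation of alkenyl(methoxy)carbene chromium complexes with terminal alkynes; benzannulations with 1-alkoxyalkynes are few and concern aryl and heteroaryl carbene complexes, and the second half of the sequence has its own analogy in the cyclisation of chromium dienyl(alkoxy)carbene complexes with CO insertion to ortho-alkoxyphenols. The one ring is closed by a disrotatory six-electron electrocyclisation of the metal-bound triene C4=C5, C6=C1, C2=C3, and no stereocentre is created. The selectivity needed is the orientation of the alkyne, with the methoxy carbon next to the CO-derived C4: the steric rule for terminal alkynes (hydrogen end to the carbene carbon) and oxygen stabilisation of the carbene at C5 call for the same orientation. CO insertion in preference to direct five-ring closure is favoured by chromium, by an alkoxy rather than amino carbene and by a weakly coordinating solvent at moderate dilution, and the (E)-alkene of 10 places C3 within reach of the ketene. Because 13 has no β-hydrogen it cannot fragment to a ketene by a retro-ene path, so the sealed tube can be heated for as long as the donor-stabilised intermediate requires.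

Step 7
Reactants: 15 2-docosyl-4,6-dimethoxyphenol
Product: 16 2-docosyl-6-methoxy-1,4-benzoquinone
Conditions: (NH4)2Ce(NO3)6 (2.2 equiv), MeCN–THF–H2O, 0 °C
Reagents that add atoms: water, O
Why: oxidative demethylation of a 4-methoxyphenol: two one-electron oxidations give the para-oxocarbenium ion, water adds at C1 and the hemiketal loses methanol. The para-quinone is expected over the ortho-quinone, so the C5 methoxy group should survive.

Step 8
Reactants: 16 2-docosyl-6-methoxy-1,4-benzoquinone
Product: 17 3-docosyl-5-methoxybenzene-1,2,4-triyl triacetate
Conditions: Ac2O, H2SO4 (cat.), 25–40 °C
Reagents that add atoms: acetic anhydride, CC(=O)OC(C)=O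
Why: Thiele–Winter acetoxylation: acid-activated conjugate addition of acetate, enolisation to the arene and acetylation of both phenols. Addition is expected at C2, the β-carbon of the enone C4(=O)–C3=C2 and para to the methoxy group, because C6 is the electron-rich end of the enol ether and C1=O is deactivated as a vinylogous ester.

Step 9
Reactants: 17 3-docosyl-5-methoxybenzene-1,2,4-triyl triacetate
Product: 19 3-docosyl-2-hydroxy-5-methoxy-1,4-benzoquinone, via 3-docosyl-5-methoxybenzene-1,2,4-triol 18 (not isolated)
Conditions: HCl, MeOH–THF, 60 °C, N2; evaporate; then FeCl3, THF–H2O, rt
Reagents that add atoms: none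
Why: acid-catalysed transesterification frees the three phenols while the C5 group is still an ordinary aryl methyl ether, and the alcohol is removed before oxidation. The hydroxyhydroquinone 18 is then oxidised by two electrons to the 2-hydroxy-1,4-quinone, the stable tautomer.

## Compound list

1 | chromium hexacarbonyl, Cr(CO)6 | O=C=[Cr](=C=O)(=C=O)(=C=O)(=C=O)=C=O | starting material
2 | lithium acetylpentacarbonylchromate | CC([O-])=[Cr](=C=O)(=C=O)(=C=O)(=C=O)=C=O.[Li+] | intermediate
3 | pentacarbonyl(1-methoxyethylidene)chromium | CC(OC)=[Cr](=C=O)(=C=O)(=C=O)(=C=O)=C=O | intermediate
4 | 1-bromodocosane | CCCCCCCCCCCCCCCCCCCCCCBr | starting material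
5 | docosylmagnesium bromide | CCCCCCCCCCCCCCCCCCCCCC[Mg]Br | intermediate
6 | tricosanal | CCCCCCCCCCCCCCCCCCCCCCC=O | intermediate
7 | lithium pentacarbonyl(1-methoxyethenyl)chromate | [CH2-]C(OC)=[Cr](=C=O)(=C=O)(=C=O)(=C=O)=C=O.[Li+] | intermediate
8 | pentacarbonyl(3-hydroxy-1-methoxypentacosylidene)chromium, racemic | CCCCCCCCCCCCCCCCCCCCCCC(O)CC(OC)=[Cr](=C=O)(=C=O)(=C=O)(=C=O)=C=O | intermediate
9 | pentacarbonyl[1-methoxy-3-(methylsulfonyloxy)pentacosylidene]chromium, racemic | CCCCCCCCCCCCCCCCCCCCCCC(OS(C)(=O)=O)CC(OC)=[Cr](=C=O)(=C=O)(=C=O)(=C=O)=C=O | intermediate
10 | pentacarbonyl[(E)-1-methoxypentacos-2-enylidene]chromium | CCCCCCCCCCCCCCCCCCCCCC/C=C/C(OC)=[Cr](=C=O)(=C=O)(=C=O)(=C=O)=C=O | intermediate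
11 | chloroacetaldehyde dimethyl acetal (2-chloro-1,1-dimethoxyethane) | COC(CCl)OC | starting material
12 | sodium methoxyethynide | [Na+].[C-]#COC | intermediate
13 | methoxyethyne | COC#C | intermediate
14 | tricarbonyl(η6-2-docosyl-4,6-dimethoxyphenol)chromium (the dot stands for the η6 bond) | CCCCCCCCCCCCCCCCCCCCCCc1cc(OC)cc(OC)c1O.O=C=[Cr](=C=O)=C=O | intermediate
15 | 2-docosyl-4,6-dimethoxyphenol | CCCCCCCCCCCCCCCCCCCCCCc1cc(OC)cc(OC)c1O | intermediate
16 | 2-docosyl-6-methoxy-1,4-benzoquinone | CCCCCCCCCCCCCCCCCCCCCCC1=CC(=O)C=C(OC)C1=O | intermediate
17 | 3-docosyl-5-methoxybenzene-1,2,4-triyl triacetate | CCCCCCCCCCCCCCCCCCCCCCc1c(OC(C)=O)c(OC(C)=O)cc(OC)c1OC(C)=O | intermediate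
18 | 3-docosyl-5-methoxybenzene-1,2,4-triol | CCCCCCCCCCCCCCCCCCCCCCc1c(O)c(O)cc(OC)c1O | intermediate
19 | 3-docosyl-2-hydroxy-5-methoxy-1,4-benzoquinone | CCCCCCCCCCCCCCCCCCCCCCC1=C(O)C(=O)C=C(OC)C1=O | target

## Step count and risks

Total step count: 9. Longest linear sequence: 7 steps (from 4 through steps 2, 3, 4, 6, 7, 8, 9; the branch from 1 is equally long).

**Step 6 (key step).** The most likely failure is that the sequence halts after alkyne insertion, because a carbene carbon stabilised by its own methoxy group and by the enol ether beyond it is slow to take up CO. Competing losses are metal-initiated oligomerisation of the electron-rich alkyne, its [2+2] addition to the electron-poor C2=C3 bond of 10, and closure without CO to a five-membered ring. Within the strategy the first remedies are longer heating or irradiation of the stalled mixture. The fallback abandons the chromium chemistry and builds the quinone on a preformed arene; it sets out from 4 and comes back at 16. 2-Methoxyphenol is protected with chloromethyl methyl ether and i-Pr2NEt as 1-methoxy-2-(methoxymethoxy)benzene F1. This is lithiated ortho to the acetal oxygen with n-BuLi/TMEDA and alkylated with 4 to give 1-docosyl-3-methoxy-2-(methoxymethoxy)benzene F2. Acidic methanolysis gives 2-docosyl-6-methoxyphenol F3, and para-oxidation with (KSO3)2NO in buffered aqueous THF gives 16.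

**Step 3.** The C23 aldehyde may precipitate at low temperature or enolise and self-condense under the Lewis acid, so that the weakly nucleophilic carbene anion is simply re-protonated on work-up. Retro-aldol cleavage of 8 during isolation is a further loss. The fallback makes the alkenyl complex by the Fischer route; it sets out from 6 and 1 and comes back at 10. Takai iodo-olefination of 6 (CHI3, CrCl2, THF) gives (E)-1-iodotetracos-1-ene F4. Iodine–lithium exchange with t-BuLi at −78 °C gives (E)-tetracos-1-enyllithium F5, which adds to a carbonyl ligand of 1 to give lithium pentacarbonyl[(E)-pentacos-2-enoyl]chromate F6. O-methylation with Me3OBF4 gives 10.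

**Step 8.** Conjugate addition may be slow, because two donor substituents make 16 a poor acceptor, or misdirected. Possible diversions are addition at C6, and attack at C5 of the O-acylated vinylogous ester with exchange of the methoxy group for acetoxy. The fallback replaces acid-mediated acetoxylation by nucleophilic epoxidation; it sets out from 16 and comes back at 19. H2O2 and Na2CO3 in THF–H2O at 0 °C should epoxidise the electron-poor C2=C3 bond, not the enol ether, to give rac-1-docosyl-3-methoxy-7-oxabicyclo[4.1.0]hept-3-ene-2,5-dione F7. Brief treatment with cold concentrated H2SO4 opens the epoxide at the tertiary C3–O bond, and loss of the C2 proton gives 19 directly, bypassing 17 and 18.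

**Step 9.** Methyl transfer at the quinone oxidation level is the main danger. Once oxidised, C5–OMe is a vinylogous ester and C2–OH a vinylogous acid, so residual acid and alcohol can remove the one methyl or add a second. Incomplete solvolysis of the hindered C4 acetate, flanked by docosyl and methoxy, is the other. The fallback removes the acetates reductively under aprotic conditions; it sets out from 17 and comes back at 18 and then 19. LiAlH4 in THF at 0 °C under N2, with acidic work-up in the absence of any alcohol solvent, should give 18, which is oxidised with FeCl3 as in the route. No new compound is made.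

## Further compounds

F1 | step 6 | 1-methoxy-2-(methoxymethoxy)benzene | COCOc1ccccc1OC
F2 | step 6 | 1-docosyl-3-methoxy-2-(methoxymethoxy)benzene | CCCCCCCCCCCCCCCCCCCCCCc1cccc(OC)c1OCOC
F3 | step 6 | 2-docosyl-6-methoxyphenol | CCCCCCCCCCCCCCCCCCCCCCc1cccc(OC)c1O
F4 | step 3 | (E)-1-iodotetracos-1-ene | CCCCCCCCCCCCCCCCCCCCCC/C=C/I
F5 | step 3 | (E)-tetracos-1-enyllithium | CCCCCCCCCCCCCCCCCCCCCC/C=C/[Li]
F6 | step 3 | lithium pentacarbonyl[(E)-pentacos-2-enoyl]chromate | CCCCCCCCCCCCCCCCCCCCCC/C=C/C([O-])=[Cr](=C=O)(=C=O)(=C=O)(=C=O)=C=O.[Li+]
F7 | step 8 | rac-1-docosyl-3-methoxy-7-oxabicyclo[4.1.0]hept-3-ene-2,5-dione | CCCCCCCCCCCCCCCCCCCCCCC12OC1C(=O)C=C(OC)C2=O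
F0 | step 9 | none | none
A1 | alternative 1 | 3-docosyl-2,5-dihydroxy-1,4-benzoquinone | CCCCCCCCCCCCCCCCCCCCCCC1=C(O)C(=O)C=C(O)C1=O
A2 | alternative 1 | hexacosane-2,3-dione | CCCCCCCCCCCCCCCCCCCCCCCC(=O)C(C)=O
A3 | alternative 1 | dimethyl oxalate | COC(=O)C(=O)OC
A4 | alternative 2 | 2-docosyl-6-methoxy-3-(triisopropylsilyloxy)phenol | CCCCCCCCCCCCCCCCCCCCCCc1c(O)c(OC)ccc1O[Si](C(C)C)(C(C)C)C(C)C
A5 | alternative 2 | (E)-1-diazo-4-methoxybut-3-en-2-one | CO/C=C/C(=O)C=[N+]=[N-]
A6 | alternative 2 | 1-(triisopropylsilyloxy)tetracos-1-yne | CCCCCCCCCCCCCCCCCCCCCCC#CO[Si](C(C)C)(C(C)C)C(C)C
A7 | alternative 3 | methyl 6-docosyl-2,4-dihydroxybenzoate | CCCCCCCCCCCCCCCCCCCCCCc1cc(O)cc(O)c1C(=O)OC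
A8 | alternative 3 | methyl 3,5,7-trioxononacosanoate | CCCCCCCCCCCCCCCCCCCCCCC(=O)CC(=O)CC(=O)CC(=O)OC
A9 | alternative 3 | 5-docosylbenzene-1,3-diol (5-docosylresorcinol) | CCCCCCCCCCCCCCCCCCCCCCc1cc(O)cc(O)c1
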